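**Plan**

1. Locants are those of the azulene core (five-membered ring C1, C2, C3, C3a, C8a; seven-membered ring C3a, C4–C8, C8a). After removal of a phenylthio handle at C2, the retrosynthesis cuts C1–C2 and C3a–C8a in one transform, a thionium-initiated Prins cyclization that ends in a pinacol shift.
2. This is possible because the C8 ketone carries the quaternary C8a, which is bonded to ring-fusion C3a. Sending C3a back to C8 turns the seven-membered ring into a cyclohexenyl silyl ether (C3a, C4, C5, C6, C7, C8) and the five-membered ring into an isopropenyl group (C8a, C1) plus a dithioacetal side chain (C2, C3).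
3. Further cuts: C2–C3 (dithioacetal anion + isopropyl ketone), C8–C8a (isopropenyl Grignard + enone), the ester C–O, and the cyclohexene by a Diels–Alder transform (C4–C5 and C3a–C8), with the isopropyl ketone and the C4 oxygen tied up as 2,2-dimethylfuran-3(2H)-one.
4. Forward order of rings: cyclohexene (Diels–Alder, fused to the temporary furanone), furanone opened with SmI2, side chain and carbinols built on the six-membered ring, then the key step closes the five-membered ring and enlarges the six-membered ring to the seven-membered enone.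
5. Stereochemistry: the cyclic cis dienophile fixes C3a/C4; a lipase resolution gives the absolute configuration; chelation-controlled addition sets C3; Grignard addition anti to the side chain sets the carbinol that steers the key step; the stereospecific 1,2-shift sets C8a (cis ring fusion).

Key step: step 11

Assumption: 2,2-dimethylfuran-3(2H)-one is taken as purchasable; compounds 4 and 5 are racemates and are written as both enantiomers.

**Route**

Step 1
Reactants: 1 3-methylbut-2-enal
Product: 2 (E)-tert-butyl(dimethyl)[(3-methylbuta-1,3-dien-1-yl)oxy]silane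
Conditions: TBSOTf, Et3N, Et2O, 0 °C to rt
Reagents that add atoms: tert-butyldimethylsilyl trifluoromethanesulfonate (TBSOTf), CC(C)(C)[Si](C)(C)OS(=O)(=O)C(F)(F)F
Why: O-silylation of the enal followed by γ-deprotonation (silyl dienol ether formation) should give the 1-silyloxy diene, the E enol ether being favoured on steric grounds.

Step 2
Reactants: 2 (E)-tert-butyl(dimethyl)[(3-methylbuta-1,3-dien-1-yl)oxy]silane; 3 2,2-dimethylfuran-3(2H)-one
Product: 4 rac-(3aS,4R,7aS)-4-{[tert-butyl(dimethyl)silyl]oxy}-2,2,6-trimethyl-3a,4,7,7a-tetrahydro-1-benzofuran-3(2H)-one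
Conditions: Me2AlCl (20 mol %), CH2Cl2, −40 to 0 °C
Reagents that add atoms: none
Why: In this Lewis-acid-catalysed Diels–Alder reaction the nucleophilic CH2 terminus of the diene should bond to C5 of the furanone (β-carbon of the enone) and the silyloxy-bearing terminus to C4; suprafacial addition to the cyclic cis alkene fixes the cis ring fusion and the endo transition state places the silyloxy group cis to the C3a–C3 bond.

Step 3
Reactants: 4 rac-(3aS,4R,7aS)-4-{[tert-butyl(dimethyl)silyl]oxy}-2,2,6-trimethyl-3a,4,7,7a-tetrahydro-1-benzofuran-3(2H)-one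
Product: 5 rac-1-[(1S,2R,6S)-2-{[tert-butyl(dimethyl)silyl]oxy}-6-hydroxy-4-methylcyclohex-3-en-1-yl]-2-methylpropan-1-one
Conditions: SmI2 (2.5 equiv), THF, MeOH, −78 °C
Reagents that add atoms: none
Why: In this samarium diiodide reduction of an α-alkoxy ketone the ketyl expels the α carbon–oxygen bond (O1–C2) and the trivalent samarium enolate, formed on the gem-dimethyl side only, is protonated by MeOH, so the isopropyl ketone and the free hydroxyl should appear with the two ring stereocenters next to them untouched.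

Step 4
Reactants: 5 rac-1-[(1S,2R,6S)-2-{[tert-butyl(dimethyl)silyl]oxy}-6-hydroxy-4-methylcyclohex-3-en-1-yl]-2-methylpropan-1-one
Product: 6 1-[(1S,2R,6S)-2-{[tert-butyl(dimethyl)silyl]oxy}-6-hydroxy-4-methylcyclohex-3-en-1-yl]-2-methylpropan-1-one (single enantiomer, recovered alcohol)
Conditions: Amano lipase PS (Burkholderia cepacia lipase), vinyl acetate, MTBE, 30 °C, stopped shortly after half conversion
Reagents that add atoms: none
Why: In this lipase-catalysed kinetic resolution by transesterification the Kazlauskas rule predicts faster acetylation of the enantiomer with the R carbinol carbon (substituted ring CH as large group, ring CH2 as medium group), so the wanted 6S alcohol should be recovered unchanged and separated from the acetate.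

Step 5
Reactants: 6 1-[(1S,2R,6S)-2-{[tert-butyl(dimethyl)silyl]oxy}-6-hydroxy-4-methylcyclohex-3-en-1-yl]-2-methylpropan-1-one
Product: 7 (2R)-2-[(1S,2R,6S)-2-{[tert-butyl(dimethyl)silyl]oxy}-6-hydroxy-4-methylcyclohex-3-en-1-yl]-3-methyl-1,1-bis(phenylsulfanyl)butan-2-ol
Conditions: (PhS)2CH2 (2.6 equiv), n-BuLi (2.5 equiv), THF, 0 °C; then 6, −78 °C; H2O quench
Reagents that add atoms: bis(phenylsulfanyl)methane, C(Sc1ccccc1)Sc1ccccc1
Why: In this 1,2-addition of bis(phenylthio)methyllithium the lithium alkoxide at C6 and the ketone oxygen should form a six-membered chelate, and attack on the carbonyl face next to H-1 and anti to the silyloxy-bearing C2 (also the Felkin–Anh face) should set the tertiary carbinol as drawn.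

Step 6
Reactants: 7 (2R)-2-[(1S,2R,6S)-2-{[tert-butyl(dimethyl)silyl]oxy}-6-hydroxy-4-methylcyclohex-3-en-1-yl]-3-methyl-1,1-bis(phenylsulfanyl)butan-2-ol
Product: 8 (1S,2S,3R)-2-[(2R)-2-hydroxy-3-methyl-1,1-bis(phenylsulfanyl)butan-2-yl]-5-methylcyclohex-4-ene-1,3-diol
Conditions: tetrabutylammonium fluoride (TBAF), THF, 0 °C to rt
Reagents that add atoms: none
Why: Fluoride-induced cleavage of the silyl ether (Si–F bond formation) should free the allylic alcohol without touching a stereocenter.

Step 7
Reactants: 8 (1S,2S,3R)-2-[(2R)-2-hydroxy-3-methyl-1,1-bis(phenylsulfanyl)butan-2-yl]-5-methylcyclohex-4-ene-1,3-diol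
Product: 9 (5S,6R)-5-hydroxy-6-[(2R)-2-hydroxy-3-methyl-1,1-bis(phenylsulfanyl)butan-2-yl]-3-methylcyclohex-2-en-1-one
Conditions: MnO2 (activated, excess), CH2Cl2, rt
Reagents that add atoms: none
Why: Manganese dioxide oxidation is selective for the allylic secondary alcohol, so the homoallylic hydroxyl, the tertiary alcohol and the dithioacetal should survive and the enone should form under neutral conditions that avoid retro-aldol cleavage and β-elimination.

Step 8
Reactants: 9 (5S,6R)-5-hydroxy-6-[(2R)-2-hydroxy-3-methyl-1,1-bis(phenylsulfanyl)butan-2-yl]-3-methylcyclohex-2-en-1-one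
Product: 10 (1S,2S,3R)-2-[(2R)-2-hydroxy-3-methyl-1,1-bis(phenylsulfanyl)butan-2-yl]-5-methyl-3-(prop-1-en-2-yl)cyclohex-4-ene-1,3-diol
Conditions: isopropenylmagnesium bromide (5 equiv), LaCl3·2LiCl (30 mol %), THF, −78 to −30 °C
Reagents that add atoms: isopropenylmagnesium bromide, CC(=C)[Mg]Br
Why: In this lanthanum-assisted Grignard 1,2-addition to the β,β-disubstituted enone the reagent should approach anti to the bulky C6 side chain (equatorial attack, as with 2-substituted cyclohexanones) and away from the axial C5 alkoxide, which places the new hydroxyl cis to the side chain and to the C5 oxygen.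

Step 9
Reactants: 10 (1S,2S,3R)-2-[(2R)-2-hydroxy-3-methyl-1,1-bis(phenylsulfanyl)butan-2-yl]-5-methyl-3-(prop-1-en-2-yl)cyclohex-4-ene-1,3-diol
Product: 11 (1S,5R,6S)-5-hydroxy-6-[(2R)-2-hydroxy-3-methyl-1,1-bis(phenylsulfanyl)butan-2-yl]-3-methyl-5-(prop-1-en-2-yl)cyclohex-3-en-1-yl 4-methoxybenzoate
Conditions: 4-methoxybenzoyl chloride (1.2 equiv), pyridine, 4-(dimethylamino)pyridine (cat.), CH2Cl2, 0 °C
Reagents that add atoms: 4-methoxybenzoyl chloride, COc1ccc(C(Cl)=O)cc1
Why: This 4-(dimethylamino)pyridine-catalysed acylation should be selective for the only secondary alcohol, since the two tertiary alcohols do not react under these conditions, and the carbinol configuration is retained.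

Step 10
Reactants: 11 (1S,5R,6S)-5-hydroxy-6-[(2R)-2-hydroxy-3-methyl-1,1-bis(phenylsulfanyl)butan-2-yl]-3-methyl-5-(prop-1-en-2-yl)cyclohex-3-en-1-yl 4-methoxybenzoate
Product: 12 (1S,5R,6S)-3-methyl-6-{(2R)-3-methyl-1,1-bis(phenylsulfanyl)-2-[(trimethylsilyl)oxy]butan-2-yl}-5-(prop-1-en-2-yl)-5-[(trimethylsilyl)oxy]cyclohex-3-en-1-yl 4-methoxybenzoate
Conditions: TMSOTf (3 equiv), 2,6-lutidine (5 equiv), CH2Cl2, −78 °C
Reagents that add atoms: trimethylsilyl trifluoromethanesulfonate (TMSOTf), C[Si](C)(C)OS(=O)(=O)C(F)(F)F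
Why: Base-buffered silyl ether formation at low temperature should cap both tertiary alcohols before the doubly allylic carbinol can ionise, and the silyl ethers keep the hydroxyls from trapping the thionium ion in the next step.

Step 11
Reactants: 12 (1S,5R,6S)-3-methyl-6-{(2R)-3-methyl-1,1-bis(phenylsulfanyl)-2-[(trimethylsilyl)oxy]butan-2-yl}-5-(prop-1-en-2-yl)-5-[(trimethylsilyl)oxy]cyclohex-3-en-1-yl 4-methoxybenzoate
Product: 15 (2R,3R,3aR,4S,8aS)-6,8a-dimethyl-8-oxo-2-(phenylsulfanyl)-3-(propan-2-yl)-3-[(trimethylsilyl)oxy]-1,2,3,3a,4,5,8,8a-octahydroazulen-4-yl 4-methoxybenzoate, via thionium ion 13 (not isolated), via tertiary carbocation 14 (not isolated)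
Conditions: dimethyl(methylthio)sulfonium tetrafluoroborate (DMTSF, 1.5 equiv), 2,6-di-tert-butyl-4-methylpyridine (0.5 equiv), CH2Cl2, −78 to −20 °C
Reagents that add atoms: none
Why: DMTSF transfers MeS+ to one sulfur of the dithioacetal and loss of PhSSMe gives thionium ion 13, whose carbon is attacked by the CH2 terminus of the isopropenyl group (C1–C2 bond) through a chair-like six-membered transition state to give tertiary cation 14; the ring bond C8–C3a then shifts from the silyloxy carbon to the cationic carbon (C3a–C8a bond) while Me3Si leaves as Me3SiF and the carbinol carbon becomes the C8 ketone. The closest known reaction type is the pinacol-terminated Prins cyclization in its thionium-initiated, ring-enlarging cyclopentane-annulation form. The five-membered ring is closed by a 6-endo-trig attack of the alkene on the thionium carbon followed by contraction of that six-membered ring in the 1,2-shift, and the seven-membered ring is not closed by a ring bond of its own but grows out of the cyclohexene by one-carbon ring expansion in the same shift. The quaternary C8a is set by the suprafacial 1,2-shift inside a rigid trans-fused bicyclic chair (isopropenyl trans to the side chain, ring carbon C4 equatorial), which can deliver only the cis ring fusion; C3a migrates with retention, C3 and C4 are carried over from 12, and the C2–S centre (sulfur expected equatorial) is erased in step 12. The step needs capture of the thionium ion by the isopropenyl group and not by the ring alkene or a silyloxy oxygen, migration of the ring bond and not of the vinylic C7, and survival of the doubly allylic silyl ether until the alkene has attacked; these should be secured by the chair against a bridged alternative, by the alignment of the C8–C3a bond with the empty orbital at C8a, and by the thiophilic, non-acidic activator at low temperature.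

Step 12
Reactants: 15 (2R,3R,3aR,4S,8aS)-6,8a-dimethyl-8-oxo-2-(phenylsulfanyl)-3-(propan-2-yl)-3-[(trimethylsilyl)oxy]-1,2,3,3a,4,5,8,8a-octahydroazulen-4-yl 4-methoxybenzoate
Product: 17 (3R,3aR,4S,8aS)-3-hydroxy-6,8a-dimethyl-8-oxo-3-(propan-2-yl)-1,2,3,3a,4,5,8,8a-octahydroazulen-4-yl 4-methoxybenzoate (target), via desulfurized silyl ether 16 (not isolated)
Conditions: Raney Ni (W-2, deactivated in refluxing acetone), EtOH, rt; then pyridinium p-toluenesulfonate, MeOH, rt
Reagents that add atoms: none
Why: Raney nickel hydrogenolysis of the C–S bond (desulfurization) should replace the phenylsulfanyl group by hydrogen while the deactivated catalyst spares the conjugated trisubstituted alkene and the ester, and mild acid methanolysis then removes the tertiary trimethylsilyl ether without touching a stereocenter.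

**Compound list**

1 | 3-methylbut-2-enal | CC(C)=CC=O | starting material
2 | (E)-tert-butyl(dimethyl)[(3-methylbuta-1,3-dien-1-yl)oxy]silane | CC(=C)/C=C/O[Si](C)(C)C(C)(C)C | intermediate
3 | 2,2-dimethylfuran-3(2H)-one | CC1(C)OC=CC1=O | starting material
4 | rac-(3aS,4R,7aS)-4-{[tert-butyl(dimethyl)silyl]oxy}-2,2,6-trimethyl-3a,4,7,7a-tetrahydro-1-benzofuran-3(2H)-one (cis-fused, silyloxy cis to the C3a–C3 bond; racemate) | CC1(C)O[C@H]2CC(C)=C[C@@H](O[Si](C)(C)C(C)(C)C)[C@H]2C1=O.CC1(C)O[C@@H]2CC(C)=C[C@H](O[Si](C)(C)C(C)(C)C)[C@@H]2C1=O | intermediate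
5 | rac-1-[(1S,2R,6S)-2-{[tert-butyl(dimethyl)silyl]oxy}-6-hydroxy-4-methylcyclohex-3-en-1-yl]-2-methylpropan-1-one (all-cis; racemate) | O[C@H]1CC(C)=C[C@@H](O[Si](C)(C)C(C)(C)C)[C@H]1C(=O)C(C)C.O[C@@H]1CC(C)=C[C@H](O[Si](C)(C)C(C)(C)C)[C@@H]1C(=O)C(C)C | intermediate
6 | 1-[(1S,2R,6S)-2-{[tert-butyl(dimethyl)silyl]oxy}-6-hydroxy-4-methylcyclohex-3-en-1-yl]-2-methylpropan-1-one | O[C@H]1CC(C)=C[C@@H](O[Si](C)(C)C(C)(C)C)[C@H]1C(=O)C(C)C | intermediate
7 | (2R)-2-[(1S,2R,6S)-2-{[tert-butyl(dimethyl)silyl]oxy}-6-hydroxy-4-methylcyclohex-3-en-1-yl]-3-methyl-1,1-bis(phenylsulfanyl)butan-2-ol | O[C@H]1CC(C)=C[C@@H](O[Si](C)(C)C(C)(C)C)[C@H]1[C@](O)(C(C)C)C(Sc1ccccc1)Sc1ccccc1 | intermediate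
8 | (1S,2S,3R)-2-[(2R)-2-hydroxy-3-methyl-1,1-bis(phenylsulfanyl)butan-2-yl]-5-methylcyclohex-4-ene-1,3-diol | O[C@H]1CC(C)=C[C@@H](O)[C@H]1[C@](O)(C(C)C)C(Sc1ccccc1)Sc1ccccc1 | intermediate
9 | (5S,6R)-5-hydroxy-6-[(2R)-2-hydroxy-3-methyl-1,1-bis(phenylsulfanyl)butan-2-yl]-3-methylcyclohex-2-en-1-one | O[C@H]1CC(C)=CC(=O)[C@H]1[C@](O)(C(C)C)C(Sc1ccccc1)Sc1ccccc1 | intermediate
10 | (1S,2S,3R)-2-[(2R)-2-hydroxy-3-methyl-1,1-bis(phenylsulfanyl)butan-2-yl]-5-methyl-3-(prop-1-en-2-yl)cyclohex-4-ene-1,3-diol | O[C@H]1CC(C)=C[C@](O)(C(C)=C)[C@H]1[C@](O)(C(C)C)C(Sc1ccccc1)Sc1ccccc1 | intermediate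
11 | (1S,5R,6S)-5-hydroxy-6-[(2R)-2-hydroxy-3-methyl-1,1-bis(phenylsulfanyl)butan-2-yl]-3-methyl-5-(prop-1-en-2-yl)cyclohex-3-en-1-yl 4-methoxybenzoate | COc1ccc(cc1)C(=O)O[C@H]2CC(C)=C[C@](O)(C(C)=C)[C@H]2[C@](O)(C(C)C)C(Sc3ccccc3)Sc4ccccc4 | intermediate
12 | (1S,5R,6S)-3-methyl-6-{(2R)-3-methyl-1,1-bis(phenylsulfanyl)-2-[(trimethylsilyl)oxy]butan-2-yl}-5-(prop-1-en-2-yl)-5-[(trimethylsilyl)oxy]cyclohex-3-en-1-yl 4-methoxybenzoate | COc1ccc(cc1)C(=O)O[C@H]2CC(C)=C[C@](O[Si](C)(C)C)(C(C)=C)[C@H]2[C@](O[Si](C)(C)C)(C(C)C)C(Sc3ccccc3)Sc4ccccc4 | intermediate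
13 | S-phenyl thionium ion from 12 (one PhS lost; tetrafluoroborate) | COc1ccc(cc1)C(=O)O[C@H]2CC(C)=C[C@](O[Si](C)(C)C)(C(C)=C)[C@H]2[C@](O[Si](C)(C)C)(C(C)C)C=[S+]c3ccccc3.F[B-](F)(F)F | intermediate
14 | tertiary carbocation after Prins closure (trans-fused bicycle, cationic carbon is the later C8a; tetrafluoroborate) | COc1ccc(cc1)C(=O)O[C@H]2CC(C)=C[C@]3(O[Si](C)(C)C)[C+](C)C[C@@H](Sc4ccccc4)[C@@](O[Si](C)(C)C)(C(C)C)[C@@H]23.F[B-](F)(F)F | intermediate
15 | (2R,3R,3aR,4S,8aS)-6,8a-dimethyl-8-oxo-2-(phenylsulfanyl)-3-(propan-2-yl)-3-[(trimethylsilyl)oxy]-1,2,3,3a,4,5,8,8a-octahydroazulen-4-yl 4-methoxybenzoate | COc1ccc(cc1)C(=O)O[C@H]2CC(C)=CC(=O)[C@@]3(C)C[C@@H](Sc4ccccc4)[C@@](O[Si](C)(C)C)(C(C)C)[C@@H]23 | intermediate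
16 | (3R,3aR,4S,8aS)-6,8a-dimethyl-8-oxo-3-(propan-2-yl)-3-[(trimethylsilyl)oxy]-1,2,3,3a,4,5,8,8a-octahydroazulen-4-yl 4-methoxybenzoate | COc1ccc(cc1)C(=O)O[C@H]2CC(C)=CC(=O)[C@@]3(C)CC[C@@](O[Si](C)(C)C)(C(C)C)[C@@H]23 | intermediate
17 | (3R,3aR,4S,8aS)-3-hydroxy-6,8a-dimethyl-8-oxo-3-(propan-2-yl)-1,2,3,3a,4,5,8,8a-octahydroazulen-4-yl 4-methoxybenzoate | COc1ccc(cc1)C(=O)O[C@H]2CC(C)=CC(=O)[C@@]3(C)CC[C@@](O)(C(C)C)[C@@H]23 | target

**Summary**

Total step count: 12. Longest linear sequence: 12 steps (1 to 17; the furanone 3 enters at step 2).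

**Steps most likely to fail**

Step 11. The chair-like closure places the isopropyl group syn-axial to the C–OSi bond and may be slow. A 1,2-shift at the silyloxy carbinol next to the thionium carbon, capture of the thionium ion by a silyloxy oxygen, or ionisation of the doubly allylic silyl ether could then take over. Fallback, from 12: oxidative hydrolysis of the dithioacetal (PhI(OCOCF3)2, NaHCO3, aqueous MeCN, 0 °C) should give the α-silyloxy aldehyde F1. SnCl4 (CH2Cl2, −78 °C) then starts the same Prins–pinacol cascade from a tin-bound oxocarbenium ion instead of a thionium ion and should give the C2-hydroxy hydroazulenone F2. The C2 hydroxyl is converted into the O-phenyl thionocarbonate F3 (PhOC(S)Cl, pyridine, 4-(dimethylamino)pyridine) and removed by Barton–McCombie deoxygenation (Bu3SnH, AIBN, toluene, 80 °C). This returns to 16, which is desilylated as in step 12.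

Step 2. The furanone is a vinylogous ester and a weak dienophile, so cycloaddition may be slow and Lewis-acid-induced desilylation or Mukaiyama–Michael opening of the diene may win. Fallback, from 3: bromination–dehydrobromination (Br2, CH2Cl2, 0 °C; then Et3N) should give 4-bromo-2,2-dimethylfuran-3(2H)-one F4, an α-bromo enone and a better dienophile. Its Diels–Alder reaction with 2 under the same conditions should give the angular bromide F5 with the same regiochemistry and cis ring fusion. Radical debromination (Bu3SnH, AIBN, toluene, 80 °C) delivers hydrogen to the α-keto radical on the convex face and returns to the cis-fused 4.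

Step 5. Addition of the bulky, stabilised carbanion to the hindered ketone may be slow, so that enolisation with epimerisation at C1, retro-aldol opening of the lithium aldolate or poor facial selectivity competes. Fallback, from 6: the smaller and more reactive (phenylthio)methyllithium (thioanisole, n-BuLi, DABCO, THF, 0 °C; then 6, −78 °C) should add under the same chelation control to give the β-hydroxy sulfide F6. Deprotonation next to sulfur (s-BuLi, TMEDA, THF, −78 °C, excess base for the two alkoxides) and sulfenylation with PhSSPh then installs the second phenylthio group and returns to 7.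

Further compounds
F1 | step 11 | α-silyloxy aldehyde (dithioacetal carbon of 12 as CHO) | COc1ccc(cc1)C(=O)O[C@H]2CC(C)=C[C@](O[Si](C)(C)C)(C(C)=C)[C@H]2[C@](O[Si](C)(C)C)(C(C)C)C=O
F2 | step 11 | C2-hydroxy analogue of 15 (OH in place of SPh) | COc1ccc(cc1)C(=O)O[C@H]2CC(C)=CC(=O)[C@@]3(C)C[C@@H](O)[C@@](O[Si](C)(C)C)(C(C)C)[C@@H]23
F3 | step 11 | C2 O-phenyl thionocarbonate of F2 | COc1ccc(cc1)C(=O)O[C@H]2CC(C)=CC(=O)[C@@]3(C)C[C@@H](OC(=S)Oc4ccccc4)[C@@](O[Si](C)(C)C)(C(C)C)[C@@H]23
F4 | step 2 | 4-bromo-2,2-dimethylfuran-3(2H)-one | CC1(C)OC=C(Br)C1=O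
F5 | step 2 | rac-3a-bromo analogue of 4 (cis-fused, racemate) | CC1(C)O[C@H]2CC(C)=C[C@@H](O[Si](C)(C)C(C)(C)C)[C@@]2(Br)C1=O.CC1(C)O[C@@H]2CC(C)=C[C@H](O[Si](C)(C)C(C)(C)C)[C@]2(Br)C1=O
F6 | step 5 | β-hydroxy sulfide (mono-phenylthio analogue of 7) | O[C@H]1CC(C)=C[C@@H](O[Si](C)(C)C(C)(C)C)[C@H]1[C@](O)(C(C)C)CSc1ccccc1
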